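## Structural features

Target 23 is 3,5,2',4'-tetrahydroxy-7,8,5'-trimethoxyflavone. Benzo ring A is fused along C4a–C8a to the 4-pyranone ring C, and ring C carries aryl ring B through the single bond C2–C1'. Ring A is oxygenated at every carbon except C6 (5-OH, 7-OMe, 8-OMe, O1 on C8a). Ring B has the 1,2,4-trioxygenated pattern 2'-OH, 4'-OH, 5'-OMe. Compound 23 has no stereocentre; the only ones in the route are the adjacent C2 and C3 of chromanones 19 to 21, and both become sp2 on oxidation. The fragile parts are the hydroquinone-like ring B (2'-OH para to 5'-OMe) and the enolic 3-OH, both sensitive to air in base, together with three methyl ethers that must survive beside four free hydroxyls. Strong acid is a further hazard, because opening and reclosing ring C (Wessely–Moser rearrangement) would turn the 5,7,8 pattern into the 5,6,7 pattern. The skeleton is not the real difficulty. The difficulty is telling the oxygens apart and closing ring C between two electron-rich, ortho-crowded arenes without a carbanion at C3, which sits beta to the leaving group O1. The key step uses the fact that C3 (enol carbon) and C4 (ketone carbon) of ring C are adjacent oxidised carbons. This is an oxidised α-ketol, and it can be traced to the union of the formyl carbon on C4a of ring A with the keto carbon of an α-keto ester.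

## Logic of the disconnections

**23 to 22.** The three O–CH2Ph bonds on O5, O2' and O4' are restored. All hydroxyls that need masking then carry one kind of group that leaves under neutral hydrogenolysis. If O5 were a methyl ether, a Lewis acid would have to distinguish it from the crowded 8-OMe and from the 5'-OMe next to a boron-binding phenol. The gain is a set of non-phenolic, air-stable intermediates. The demand is that the pyranone, the enol and the methyl ethers ignore H2 on palladium, and that O5 is benzylated from the outset.

**22 to 21.** No skeletal bond is cut. The C2=C3 π bond is replaced by C2–H and C3–H, which brings ring C down to the α-ketol level. The gain is a saturated ring C that a carbonyl–carbonyl coupling can reach. The demand is an oxidant that attacks the ketol and not the two donor-rich rings.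

**21 to 19 (through 20).** The bond from C3 to a carboxyl carbon is put back. This ester makes C3 a strongly electrophilic ketone one stage earlier, and it is lost as CO2 afterwards. The gain is a well-activated acceptor for the ring closure. The demand is ester removal without α-ketol rearrangement or opening of ring C.

**19 to 18.** The C3–C4 bond is cut, which opens ring C. C4 becomes an aldehyde on ring A and C3 becomes the ketone of an α-keto ester, tethered through O1–C2. The bicyclic ketol reduces to an aryl ether with one donor and one acceptor carbonyl. The demand is polarity inversion at C4 only, under conditions mild enough to leave the acidic C2–H alone.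

**18 to 7 + 17.** The O1–C2 bond is cut. It is the only link between the halves, so the route becomes convergent, with two fragments of equal length. The demand is that the hindered, hydrogen-bonded phenoxide of 7 displaces the benzylic chloride of 17 faster than base enolises either 17 or 18.

**17 to 14 + 15 (through 16).** The C2–C3 bond and the C2–Cl bond are cut together. One condensation delivers C3, the ester carbon and the leaving group, so no electrophilic halogen ever meets ring B. The gain is three carbons and two functional groups in one operation. The demand is that the deactivated aldehyde of 14 accepts the enolate of 15, and that no alcohol is present to solvolyse the labile chloride.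

**14 to 12 (through 13).** The C1'–CHO bond is cut. The position para to one benzyloxy group and ortho to the other is by far the most nucleophilic carbon of 12. The gain is a simple trialkoxybenzene. The demand is regiocontrol by electronics alone.

**12 to 11 to 9 to 8 (through 10).** Two O–benzyl bonds are cut, and the aryl C–O bond at the future C2' is traced back to an aryl–CHO bond. Compound 8 already holds the methoxy and hydroxy groups in the right relation. The demand is aryl, not hydride, migration in the peracid oxidation.

**7 to 6.** The C4a–C4 bond is cut. Compound 6 has a single free position ortho to its hydroxyl, so a chelation-directed formylation has only one outcome. The demand is ortho delivery, with no attack at the equally activated para carbon.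

**6 to 5 to 4 to 2 to 1 (through 3).** The temporary acetal on the future O1 is returned, the O5–benzyl bond is cut, and the aryl C–O bond at C5 is traced to the aldehyde carbon of 1. The two ring A oxygens flanking the future C4a are therefore never equivalent and cannot be confused. The demand is a mask on O1 that survives peracid and carbonate and leaves without touching the benzyl ether.

## Other disconnections considered

**Alternative 1:** The cut is C1'–C6' inside ring B. All six ring B carbons are traced to a pyranone in 3-(benzyloxy)-5,7,8-trimethoxy-2-[(5-methoxy-4-oxo-4H-pyran-2-yl)methyl]-4H-chromen-4-one A1.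
- **Forward step:** Base would add to C6 of the monocyclic pyranone and open it to a 1,3-diketone bearing a masked aldehyde. The methylene between the two heterocycles would then condense on that aldehyde carbon and aromatise to 3-(benzyloxy)-2-(2,4-dihydroxy-5-methoxyphenyl)-5,7,8-trimethoxy-4H-chromen-4-one A2.
- **In favour:** The step is an isomerisation. The 2',4',5' oxygen pattern is inherited from cheap kojic acid A3, and ring B needs no protecting group. Ring C is aromatic from the start, so no stereocentre or oxidation-level detour arises. On ring B step economy and on oxidation-state economy it is better than the chosen plan, which spends four steps on 14 and two on adjusting ring C.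
- **Against:** A1 holds two 4-pyranone rings that are both electrophilic at their oxygen-bearing carbons, so base could equally cleave ring C. The opened chain would rest as the enolate of its most acidic site, the future C3', with the aldehyde locked as a vinylogous carboxylate. The required bond would therefore join a weakly acidic carbon to a deactivated electrophile.
- **Further costs:** A2 still carries a 5-methyl ether, which brings back the Lewis acid selection problem, now beside free phenols. The same tetraoxygenated ring A phenol is needed, plus a C-acylation and a one-carbon homologation of A3.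
- **Comparison:** The chosen closure has one possible donor and one acceptor, which is the clearer mechanism. Overall step counts should be about equal.

**Alternative 2:** Ring A is cut at C4a–C5 and, one stage earlier, at C8–C8a. This leads to 4-{5-(benzyloxy)-6-[2,4-bis(benzyloxy)-5-methoxyphenyl]-4-oxo-4H-pyran-2-yl}-4-hydroxy-3-methoxycyclobut-2-en-1-one A4.
- **Forward step:** Heating would open the four-membered ring to a hydroxy vinylketene. Six-electron closure onto the neighbouring pyranone C=C and tautomerisation (Moore-type ring expansion) would give 3-(benzyloxy)-2-[2,4-bis(benzyloxy)-5-methoxyphenyl]-5,8-dihydroxy-7-methoxy-4H-chromen-4-one A5.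
- **Access to A4:** It would come from 3-methoxycyclobut-3-ene-1,2-dione A6 and the C6-metalated form of 3-(benzyloxy)-2-[2,4-bis(benzyloxy)-5-methoxyphenyl]-4H-pyran-4-one A7.
- **In favour:** The hard 5,7,8 pattern is written regiospecifically. The 5-OH appears free and chelated, so only the 8-OH would be methylated. The conditions are neutral, with no acidic C–H at risk. On ring A oxygen differentiation and on mildness it is better than the chosen plan, which needs five arene manipulations for 7.
- **Against:** A7 already contains rings B and C, so the ring C problem is moved rather than solved. Metalation at C6 of a 4-pyranone competes with nucleophilic attack on the ring. A6 needs its own preparation. The closure must engage an electron-poor, cross-conjugated C=C, a less familiar partner than an arene, and A5 is a hydroquinone prone to quinone formation.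
- **Comparison:** The pericyclic step is elegant and selective, but the supply of both partners should make the route longer and less certain.

**Alternative 3:** Ring A is cut at C4a–C8a, which unfolds it to methyl (4E)-8-(benzyloxy)-9-[2,4-bis(benzyloxy)-5-methoxyphenyl]-2,5-dimethoxy-3,7,9-trioxonon-4-enoate A8.
- **Forward step:** Base would make the C4a methylene acylate on the terminal ester carbon (Claisen/Dieckmann folding), with loss of methanol. Enolisation would give 2-(benzyloxy)-1-[2,4-bis(benzyloxy)-5-methoxyphenyl]-3-(2,4-dihydroxy-3,6-dimethoxyphenyl)propane-1,3-dione A9.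
- **In favour:** It mirrors the biogenesis of ring A, and the methyl groups on O5 and O8 are placed before the ring exists. A9 is a 1,3-diketone of the kind that cyclodehydrates to a 3-alkoxyflavone very dependably. For the ring C closure that follows, and for having C3 at the final oxidation level, it is better than the chosen plan.
- **Against:** A8 has several acidic sites, and the most acidic one (the future C3, between two ketones) is the wrong one. Aldol folding and O-cyclisation to pyranones compete with the Claisen mode, and the enol ether must hold the E geometry that brings C4a and C8a together. The 7-OH of A9 still needs selective methylation, and the 5-methyl ether needs selective cleavage.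
- **Comparison:** Building A8 from small acyl units would take a sequence at least as long as the two arene syntheses used here. The chosen plan trades biomimetic elegance for a precursor with one donor and one acceptor.

Key step: step 12

Assumption: compounds 16 to 21 are racemic. Where two stereocentres are present, both relative configurations are carried on together, so their SMILES have no stereodescriptors; both centres are erased in step 14.

## Steps

**Step 1**
Reactants: 1 3-hydroxy-4,5-dimethoxybenzaldehyde
Product: 2 3,4-dimethoxy-5-(methoxymethoxy)benzaldehyde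
Conditions: MOMCl, K2CO3, acetone, 0 °C to rt
Reagents that add atoms: chloromethyl methyl ether (MOMCl), COCCl
Why: Williamson-type O-alkylation of the only phenol; the acetal mask on the future O1 tolerates peracid and carbonate and is orthogonal to the benzyl ether introduced later.

**Step 2**
Reactants: 2 3,4-dimethoxy-5-(methoxymethoxy)benzaldehyde
Product: 4 3,4-dimethoxy-5-(methoxymethoxy)phenol, via aryl formate 3 (not isolated)
Conditions: mCPBA, CH2Cl2, 0 °C to rt; then K2CO3 (cat.), MeOH, rt
Reagents that add atoms: 3-chloroperoxybenzoic acid (mCPBA), OOC(=O)c1cccc(Cl)c1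
Why: Baeyer–Villiger (Dakin-type) oxidation in which the aryl group, pushed by the para methoxy group, migrates in preference to hydride; catalytic methanolysis of the formate frees the future 5-oxygen.

**Step 3**
Reactants: 4 3,4-dimethoxy-5-(methoxymethoxy)phenol
Product: 5 5-(benzyloxy)-1,2-dimethoxy-3-(methoxymethoxy)benzene
Conditions: BnBr, K2CO3, DMF, rt
Reagents that add atoms: benzyl bromide, BrCc1ccccc1
Why: Williamson ether synthesis on the single free phenol; it installs the mask of the 5-OH that leaves in the last step together with those of ring B.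

**Step 4**
Reactants: 5 5-(benzyloxy)-1,2-dimethoxy-3-(methoxymethoxy)benzene
Product: 6 5-(benzyloxy)-2,3-dimethoxyphenol
Conditions: HCl (cat.), MeOH, 45 °C
Reagents that add atoms: none
Why: Acid-catalysed acetal exchange cleaves only the methoxymethyl group; aryl benzyl and aryl methyl ethers are inert to dilute methanolic acid.

**Step 5**
Reactants: 6 5-(benzyloxy)-2,3-dimethoxyphenol
Product: 7 6-(benzyloxy)-2-hydroxy-3,4-dimethoxybenzaldehyde
Conditions: MgCl2, Et3N, (CH2O)n, MeCN, reflux; then 1 M HCl
Reagents that add atoms: paraformaldehyde (as formaldehyde), C=O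
Why: Casnati–Skattebøl ortho-formylation, in which the magnesium phenoxide delivers formaldehyde inside a chelate to the only free ortho carbon, so the activated para carbon is bypassed; a second formaldehyde takes up hydride to raise the benzylic alkoxide to the aldehyde.

**Step 6**
Reactants: 8 isovanillin (3-hydroxy-4-methoxybenzaldehyde)
Product: 9 3-(benzyloxy)-4-methoxybenzaldehyde
Conditions: BnBr, K2CO3, DMF, rt
Reagents that add atoms: benzyl bromide, BrCc1ccccc1
Why: Williamson ether synthesis; masking the phenol first keeps the peracid step away from a free, easily over-oxidised hydroxyarene.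

**Step 7**
Reactants: 9 3-(benzyloxy)-4-methoxybenzaldehyde
Product: 11 3-(benzyloxy)-4-methoxyphenol, via aryl formate 10 (not isolated)
Conditions: mCPBA, CH2Cl2, 0 °C to rt; then K2CO3 (cat.), MeOH, rt
Reagents that add atoms: 3-chloroperoxybenzoic acid (mCPBA), OOC(=O)c1cccc(Cl)c1
Why: Baeyer–Villiger oxidation with aryl migration favoured by the para methoxy group, followed by formate methanolysis; this converts the aldehyde carbon site into the future 2'-oxygen.

**Step 8**
Reactants: 11 3-(benzyloxy)-4-methoxyphenol
Product: 12 2,4-bis(benzyloxy)-1-methoxybenzene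
Conditions: BnBr, K2CO3, DMF, rt
Reagents that add atoms: benzyl bromide, BrCc1ccccc1
Why: Williamson ether synthesis on the single phenol completes the differentiated 1,2,4-trialkoxybenzene.

**Step 9**
Reactants: 12 2,4-bis(benzyloxy)-1-methoxybenzene
Product: 14 2,4-bis(benzyloxy)-5-methoxybenzaldehyde, via aryl iminium chloride 13 (not isolated)
Conditions: POCl3, DMF, 0 to 60 °C; then ice water
Reagents that add atoms: N,N-dimethylformamide, CN(C)C=O; water, O
Why: Vilsmeier–Haack formylation attacks the carbon that is para to one benzyloxy group and ortho to the other, as in the formylation of 1,2,4-trimethoxybenzene. The site between the two benzyloxy groups is blocked sterically, and the third site has only one ortho donor.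

**Step 10**
Reactants: 14 2,4-bis(benzyloxy)-5-methoxybenzaldehyde; 15 methyl dichloroacetate
Product: 17 methyl 3-[2,4-bis(benzyloxy)-5-methoxyphenyl]-3-chloro-2-oxopropanoate (racemic), via chloroglycidate 16 (not isolated)
Conditions: NaN(SiMe3)2, THF, −78 °C to rt; filtered, concentrated, used crude at once
Reagents that add atoms: none
Why: Darzens condensation of the dichloroacetate enolate gives α-chloroglycidate 16, whose donor-stabilised benzylic C–O bond ionises and collapses with transfer of chloride to the 3-chloro-2-oxo ester, a known one-operation route from aryl aldehydes. No electrophilic halogen meets ring B, and the amide base leaves no alcohol that could solvolyse the chloride.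

**Step 11**
Reactants: 7 6-(benzyloxy)-2-hydroxy-3,4-dimethoxybenzaldehyde; 17 methyl 3-[2,4-bis(benzyloxy)-5-methoxyphenyl]-3-chloro-2-oxopropanoate
Product: 18 methyl 3-[3-(benzyloxy)-2-formyl-5,6-dimethoxyphenoxy]-3-[2,4-bis(benzyloxy)-5-methoxyphenyl]-2-oxopropanoate (racemic)
Conditions: K2CO3 (1.0 equiv), acetone, 0 °C to rt
Reagents that add atoms: none
Why: Williamson alkylation of a phenoxide by an α-halo ketone that is doubly activated (adjacent carbonyl, donor aryl); any residual 16 converges on the same product by benzylic opening. One equivalent of carbonate ends as hydrogencarbonate, too weak to keep 18 enolised, which holds back a Rap–Stoermer-type aldol onto the aldehyde.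

**Step 12**
Reactants: 18 methyl 3-[3-(benzyloxy)-2-formyl-5,6-dimethoxyphenoxy]-3-[2,4-bis(benzyloxy)-5-methoxyphenyl]-2-oxopropanoate
Product: 19 methyl 5-(benzyloxy)-2-[2,4-bis(benzyloxy)-5-methoxyphenyl]-3-hydroxy-7,8-dimethoxy-4-oxochromane-3-carboxylate (racemic, both diastereomers)
Conditions: 2-(pentafluorophenyl)-6,7-dihydro-5H-pyrrolo[2,1-c][1,2,4]triazol-2-ium tetrafluoroborate (15 mol %), iPr2NEt (15 mol %), 4 Å MS, THF (0.05 M), 40 °C, Ar
Reagents that add atoms: none
Why: The amine frees the triazolylidene, which adds to the sole aldehyde, and proton transfer gives an enaminol in which C4 is nucleophilic. C4 attacks the keto carbon C3, made strongly electrophilic by the adjacent ester, and proton shift with loss of the carbene restores C4=O and returns the catalyst. The closest known reactions are the carbene-catalysed intramolecular crossed aldehyde–ketone benzoin of 2-(2-oxoalkoxy)benzaldehydes to 3-hydroxychroman-4-ones and the intermolecular aldehyde/α-keto ester cross-benzoin. Ring C closes in the 6-exo-trig mode, since the acceptor C=O lies outside the forming ring of C4, C4a, C8a, O1, C2 and C3. The new stereocentre C3 is influenced only by the resident C2 aryl group (substrate control, aryl pseudo-equatorial in a chair-like approach) because the catalyst is achiral; a mixture is acceptable since C2 and C3 are flattened in step 14. The selectivity needed is donor/acceptor chemoselectivity, secured because there is one aldehyde, because a ketone cannot become an acyl anion, and because dilution and ortho crowding disfavour intermolecular homocoupling. The acidic pentafluorophenyl triazolium needs only a catalytic tertiary amine, which keeps enolisation of C2–H and the five-membered aldol low, and the flat bicyclic carbene is small enough for a formyl group with two ortho oxygens. No carbanion ever resides on C3, so O1 is not expelled from C2.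

**Step 13**
Reactants: 19 methyl 5-(benzyloxy)-2-[2,4-bis(benzyloxy)-5-methoxyphenyl]-3-hydroxy-7,8-dimethoxy-4-oxochromane-3-carboxylate
Product: 21 5-(benzyloxy)-2-[2,4-bis(benzyloxy)-5-methoxyphenyl]-3-hydroxy-7,8-dimethoxychroman-4-one (racemic, trans expected to prevail), via keto acid 20 (not isolated)
Conditions: LiOH, THF/H2O, 0 °C; 1 M HCl to pH 3; EtOAc, 55 °C
Reagents that add atoms: none
Why: Saponification of an ester activated by the α-hydroxy and β-keto groups, then decarboxylation of β-keto acid 20 through the usual cyclic transition state after acidification; the enediol tautomerises to the aryl-conjugated ketol. The C3–H centre is uncontrolled and irrelevant.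

**Step 14**
Reactants: 21 5-(benzyloxy)-2-[2,4-bis(benzyloxy)-5-methoxyphenyl]-3-hydroxy-7,8-dimethoxychroman-4-one
Product: 22 5-(benzyloxy)-2-[2,4-bis(benzyloxy)-5-methoxyphenyl]-3-hydroxy-7,8-dimethoxy-4H-chromen-4-one
Conditions: I2, KOAc, AcOH, 100 °C
Reagents that add atoms: none
Why: Classical iodine/acetate dehydrogenation of a dihydroflavonol: enolisation toward C3, iodination and loss of HI give the 3,4-dione, which tautomerises through C2–H to the aromatic 3-hydroxy-4-pyranone. Acetate buffers HI so the benzyl ethers survive.

**Step 15**
Reactants: 22 5-(benzyloxy)-2-[2,4-bis(benzyloxy)-5-methoxyphenyl]-3-hydroxy-7,8-dimethoxy-4H-chromen-4-one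
Product: 23 2-(2,4-dihydroxy-5-methoxyphenyl)-3,5-dihydroxy-7,8-dimethoxy-4H-chromen-4-one (target)
Conditions: H2 (1 atm), 10% Pd/C, EtOAc/MeOH, rt; work-up under Ar
Reagents that add atoms: none
Why: Hydrogenolysis of three aryl benzyl ethers; methyl ethers, the pyranone and the enol are inert at one atmosphere. The neutral medium excludes demethylation and Wessely–Moser isomerisation.

## Compound list

1 | 3-hydroxy-4,5-dimethoxybenzaldehyde | COc1cc(C=O)cc(O)c1OC | starting material
2 | 3,4-dimethoxy-5-(methoxymethoxy)benzaldehyde | COCOc1cc(C=O)cc(OC)c1OC | intermediate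
3 | 3,4-dimethoxy-5-(methoxymethoxy)phenyl formate (not isolated) | COCOc1cc(OC=O)cc(OC)c1OC | intermediate
4 | 3,4-dimethoxy-5-(methoxymethoxy)phenol | COCOc1cc(O)cc(OC)c1OC | intermediate
5 | 5-(benzyloxy)-1,2-dimethoxy-3-(methoxymethoxy)benzene | COCOc1cc(OCc2ccccc2)cc(OC)c1OC | intermediate
6 | 5-(benzyloxy)-2,3-dimethoxyphenol | COc1cc(OCc2ccccc2)cc(O)c1OC | intermediate
7 | 6-(benzyloxy)-2-hydroxy-3,4-dimethoxybenzaldehyde | COc1cc(OCc2ccccc2)c(C=O)c(O)c1OC | intermediate
8 | isovanillin (3-hydroxy-4-methoxybenzaldehyde) | COc1ccc(C=O)cc1O | starting material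
9 | 3-(benzyloxy)-4-methoxybenzaldehyde | COc1ccc(C=O)cc1OCc1ccccc1 | intermediate
10 | 3-(benzyloxy)-4-methoxyphenyl formate (not isolated) | COc1ccc(OC=O)cc1OCc1ccccc1 | intermediate
11 | 3-(benzyloxy)-4-methoxyphenol | COc1ccc(O)cc1OCc1ccccc1 | intermediate
12 | 2,4-bis(benzyloxy)-1-methoxybenzene | COc1ccc(OCc2ccccc2)cc1OCc1ccccc1 | intermediate
13 | [2,4-bis(benzyloxy)-5-methoxybenzylidene]dimethyliminium chloride (not isolated) | C[N+](C)=Cc1cc(OC)c(OCc2ccccc2)cc1OCc1ccccc1.[Cl-] | intermediate
14 | 2,4-bis(benzyloxy)-5-methoxybenzaldehyde | COc1cc(C=O)c(OCc2ccccc2)cc1OCc1ccccc1 | intermediate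
15 | methyl dichloroacetate | COC(=O)C(Cl)Cl | starting material
16 | methyl 3-[2,4-bis(benzyloxy)-5-methoxyphenyl]-2-chlorooxirane-2-carboxylate (racemic, not isolated) | COC(=O)C1(Cl)OC1c1cc(OC)c(OCc2ccccc2)cc1OCc1ccccc1 | intermediate
17 | methyl 3-[2,4-bis(benzyloxy)-5-methoxyphenyl]-3-chloro-2-oxopropanoate (racemic) | COC(=O)C(=O)C(Cl)c1cc(OC)c(OCc2ccccc2)cc1OCc1ccccc1 | intermediate
18 | methyl 3-[3-(benzyloxy)-2-formyl-5,6-dimethoxyphenoxy]-3-[2,4-bis(benzyloxy)-5-methoxyphenyl]-2-oxopropanoate (racemic) | COC(=O)C(=O)C(Oc1c(OC)c(OC)cc(OCc2ccccc2)c1C=O)c1cc(OC)c(OCc2ccccc2)cc1OCc1ccccc1 | intermediate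
19 | methyl 5-(benzyloxy)-2-[2,4-bis(benzyloxy)-5-methoxyphenyl]-3-hydroxy-7,8-dimethoxy-4-oxochromane-3-carboxylate (racemic, both diastereomers) | COC(=O)C1(O)C(c2cc(OC)c(OCc3ccccc3)cc2OCc2ccccc2)Oc2c(OC)c(OC)cc(OCc3ccccc3)c2C1=O | intermediate
20 | 5-(benzyloxy)-2-[2,4-bis(benzyloxy)-5-methoxyphenyl]-3-hydroxy-7,8-dimethoxy-4-oxochromane-3-carboxylic acid (racemic, not isolated) | OC(=O)C1(O)C(c2cc(OC)c(OCc3ccccc3)cc2OCc2ccccc2)Oc2c(OC)c(OC)cc(OCc3ccccc3)c2C1=O | intermediate
21 | 5-(benzyloxy)-2-[2,4-bis(benzyloxy)-5-methoxyphenyl]-3-hydroxy-7,8-dimethoxychroman-4-one (racemic) | OC1C(c2cc(OC)c(OCc3ccccc3)cc2OCc2ccccc2)Oc2c(OC)c(OC)cc(OCc3ccccc3)c2C1=O | intermediate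
22 | 5-(benzyloxy)-2-[2,4-bis(benzyloxy)-5-methoxyphenyl]-3-hydroxy-7,8-dimethoxy-4H-chromen-4-one | COc1cc(-c2oc3c(OC)c(OC)cc(OCc4ccccc4)c3c(=O)c2O)c(OCc2ccccc2)cc1OCc1ccccc1 | intermediate
23 | 2-(2,4-dihydroxy-5-methoxyphenyl)-3,5-dihydroxy-7,8-dimethoxy-4H-chromen-4-one | COc1cc(-c2oc3c(OC)c(OC)cc(O)c3c(=O)c2O)c(O)cc1O | target

## Step count and least certain steps

Total step count: 15.
Longest linear sequence: 10 steps (steps 1 to 5 or steps 6 to 10, followed by steps 11 to 15).

**Step 12 (key step).**
- **Risk:** The formyl group is flanked by two ortho oxygens and deactivated by three donors. Carbene addition and the proton transfer to the enaminol may be slow. Amine-promoted enolisation at C2–H could then take over, with five-membered aldol closure onto the aldehyde or slow decomposition of the keto ester.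
- **Fallback:** It gives up the umpolung closure and builds ring C through a chalcone epoxide. It sets out from 7 and 14 and returns at 21.
- **To the acetophenone:** Compound 7 is protected with MOMCl and K2CO3 as 6-(benzyloxy)-3,4-dimethoxy-2-(methoxymethoxy)benzaldehyde F1. MeMgBr gives 1-[6-(benzyloxy)-3,4-dimethoxy-2-(methoxymethoxy)phenyl]ethanol F2. Dess–Martin oxidation gives 1-[6-(benzyloxy)-3,4-dimethoxy-2-(methoxymethoxy)phenyl]ethanone F3.
- **To the epoxide:** Claisen–Schmidt condensation of F3 with 14 (KOH, EtOH) gives (E)-1-[6-(benzyloxy)-3,4-dimethoxy-2-(methoxymethoxy)phenyl]-3-[2,4-bis(benzyloxy)-5-methoxyphenyl]prop-2-en-1-one F4. Weitz–Scheffer epoxidation (H2O2, NaOH, MeOH) gives the racemic trans epoxide [6-(benzyloxy)-3,4-dimethoxy-2-(methoxymethoxy)phenyl]{3-[2,4-bis(benzyloxy)-5-methoxyphenyl]oxiran-2-yl}methanone F5.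
- **Ring closure:** Methanolic HCl removes the acetal. The freed phenol then opens the epoxide at the donor-stabilised benzylic carbon to give 21.

**Step 11.**
- **Risk:** Carbonate may enolise 17 or 18 faster than the hindered, hydrogen-bonded phenoxide displaces chloride. That would lead to self-condensation of the halide, solvolysis by adventitious water, or aldol closure of the product onto its own aldehyde.
- **Fallback:** It forms O1–C2 at the alcohol oxidation level, where C2–H is not acidic. It sets out from 14 and 7 and returns at 18.
- **Sequence:** Darzens condensation of 14 with methyl chloroacetate (NaOMe) gives methyl trans-3-[2,4-bis(benzyloxy)-5-methoxyphenyl]oxirane-2-carboxylate F6. Compound 7 with catalytic Cs2CO3 in DMF opens it at the benzylic carbon to methyl 3-[3-(benzyloxy)-2-formyl-5,6-dimethoxyphenoxy]-3-[2,4-bis(benzyloxy)-5-methoxyphenyl]-2-hydroxypropanoate F7. Dess–Martin periodinane oxidises the secondary alcohol to 18 without touching the aldehyde.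

**Step 10.**
- **Risk:** Addition to the donor-deactivated aldehyde is reversible, so self-condensation of the dichloro enolate may compete. The very labile benzylic chloride may also ionise during handling, with solvolysis or oligomerisation.
- **Fallback:** It builds the pyruvate chain first and halogenates last. It sets out from 14 and returns at 17.
- **Sequence:** Erlenmeyer–Plöchl condensation with N-acetylglycine (Ac2O, NaOAc) gives (Z)-4-[2,4-bis(benzyloxy)-5-methoxybenzylidene]-2-methyloxazol-5(4H)-one F8. Aqueous NaOH followed by warm dilute HCl gives 3-[2,4-bis(benzyloxy)-5-methoxyphenyl]-2-oxopropanoic acid F9. MeI with KHCO3 in DMF gives methyl 3-[2,4-bis(benzyloxy)-5-methoxyphenyl]-2-oxopropanoate F10. N-chlorosuccinimide chlorinates its enol to 17.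

**Step 13.**
- **Risk:** Hydroxide may trigger α-ketol rearrangement with ring contraction or retro-Claisen opening at C4 before the ester is cleaved. Any base left at the decarboxylation stage may open ring C by elimination of O1 from C2.
- **Fallback:** It changes the ester so that it leaves under neutral conditions. It sets out from 14 and 7 and returns at 21.
- **Sequence:** Step 10 is run with allyl dichloroacetate to give allyl 3-[2,4-bis(benzyloxy)-5-methoxyphenyl]-3-chloro-2-oxopropanoate F11. Alkylation of 7 as in step 11 gives allyl 3-[3-(benzyloxy)-2-formyl-5,6-dimethoxyphenoxy]-3-[2,4-bis(benzyloxy)-5-methoxyphenyl]-2-oxopropanoate F12. The carbene closure of step 12 gives allyl 5-(benzyloxy)-2-[2,4-bis(benzyloxy)-5-methoxyphenyl]-3-hydroxy-7,8-dimethoxy-4-oxochromane-3-carboxylate F13.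
- **Ester removal:** Pd(PPh3)4, a zerovalent palladium complex, with morpholine in THF at rt (Tsuji–Trost deallylation) releases the β-keto acid, which decarboxylates to 21.

## Further compounds

F1 | step 12 | 6-(benzyloxy)-3,4-dimethoxy-2-(methoxymethoxy)benzaldehyde | COCOc1c(OC)c(OC)cc(OCc2ccccc2)c1C=O
F2 | step 12 | 1-[6-(benzyloxy)-3,4-dimethoxy-2-(methoxymethoxy)phenyl]ethanol (racemic) | COCOc1c(OC)c(OC)cc(OCc2ccccc2)c1C(C)O
F3 | step 12 | 1-[6-(benzyloxy)-3,4-dimethoxy-2-(methoxymethoxy)phenyl]ethanone | COCOc1c(OC)c(OC)cc(OCc2ccccc2)c1C(C)=O
F4 | step 12 | (E)-1-[6-(benzyloxy)-3,4-dimethoxy-2-(methoxymethoxy)phenyl]-3-[2,4-bis(benzyloxy)-5-methoxyphenyl]prop-2-en-1-one | COCOc1c(OC)c(OC)cc(OCc2ccccc2)c1C(=O)/C=C/c1cc(OC)c(OCc2ccccc2)cc1OCc1ccccc1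
F5 | step 12 | [6-(benzyloxy)-3,4-dimethoxy-2-(methoxymethoxy)phenyl]{3-[2,4-bis(benzyloxy)-5-methoxyphenyl]oxiran-2-yl}methanone (trans, racemic, one enantiomer drawn) | COCOc1c(OC)c(OC)cc(OCc2ccccc2)c1C(=O)[C@H]3O[C@@H]3c1cc(OC)c(OCc2ccccc2)cc1OCc1ccccc1
F6 | step 11 | methyl trans-3-[2,4-bis(benzyloxy)-5-methoxyphenyl]oxirane-2-carboxylate (racemic, one enantiomer drawn) | COC(=O)[C@H]1O[C@@H]1c1cc(OC)c(OCc2ccccc2)cc1OCc1ccccc1
F7 | step 11 | methyl 3-[3-(benzyloxy)-2-formyl-5,6-dimethoxyphenoxy]-3-[2,4-bis(benzyloxy)-5-methoxyphenyl]-2-hydroxypropanoate (racemic) | COC(=O)C(O)C(Oc1c(OC)c(OC)cc(OCc2ccccc2)c1C=O)c1cc(OC)c(OCc2ccccc2)cc1OCc1ccccc1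
F8 | step 10 | (Z)-4-[2,4-bis(benzyloxy)-5-methoxybenzylidene]-2-methyloxazol-5(4H)-one | CC1=N/C(=C\c2cc(OC)c(OCc3ccccc3)cc2OCc2ccccc2)C(=O)O1
F9 | step 10 | 3-[2,4-bis(benzyloxy)-5-methoxyphenyl]-2-oxopropanoic acid | OC(=O)C(=O)Cc1cc(OC)c(OCc2ccccc2)cc1OCc1ccccc1
F10 | step 10 | methyl 3-[2,4-bis(benzyloxy)-5-methoxyphenyl]-2-oxopropanoate | COC(=O)C(=O)Cc1cc(OC)c(OCc2ccccc2)cc1OCc1ccccc1
F11 | step 13 | allyl 3-[2,4-bis(benzyloxy)-5-methoxyphenyl]-3-chloro-2-oxopropanoate (racemic) | C=CCOC(=O)C(=O)C(Cl)c1cc(OC)c(OCc2ccccc2)cc1OCc1ccccc1
F12 | step 13 | allyl 3-[3-(benzyloxy)-2-formyl-5,6-dimethoxyphenoxy]-3-[2,4-bis(benzyloxy)-5-methoxyphenyl]-2-oxopropanoate (racemic) | C=CCOC(=O)C(=O)C(Oc1c(OC)c(OC)cc(OCc2ccccc2)c1C=O)c1cc(OC)c(OCc2ccccc2)cc1OCc1ccccc1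
F13 | step 13 | allyl 5-(benzyloxy)-2-[2,4-bis(benzyloxy)-5-methoxyphenyl]-3-hydroxy-7,8-dimethoxy-4-oxochromane-3-carboxylate (racemic, both diastereomers) | C=CCOC(=O)C1(O)C(c2cc(OC)c(OCc3ccccc3)cc2OCc2ccccc2)Oc2c(OC)c(OC)cc(OCc3ccccc3)c2C1=O
A1 | alternative 1 | 3-(benzyloxy)-5,7,8-trimethoxy-2-[(5-methoxy-4-oxo-4H-pyran-2-yl)methyl]-4H-chromen-4-one | COc1coc(Cc2oc3c(OC)c(OC)cc(OC)c3c(=O)c2OCc2ccccc2)cc1=O
A2 | alternative 1 | 3-(benzyloxy)-2-(2,4-dihydroxy-5-methoxyphenyl)-5,7,8-trimethoxy-4H-chromen-4-one | COc1cc(-c2oc3c(OC)c(OC)cc(OC)c3c(=O)c2OCc2ccccc2)c(O)cc1O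
A3 | alternative 1 | kojic acid (5-hydroxy-2-(hydroxymethyl)-4H-pyran-4-one) | OCc1cc(=O)c(O)co1
A4 | alternative 2 | 4-{5-(benzyloxy)-6-[2,4-bis(benzyloxy)-5-methoxyphenyl]-4-oxo-4H-pyran-2-yl}-4-hydroxy-3-methoxycyclobut-2-en-1-one (racemic) | COC1=CC(=O)C1(O)c1cc(=O)c(OCc2ccccc2)c(-c2cc(OC)c(OCc3ccccc3)cc2OCc2ccccc2)o1
A5 | alternative 2 | 3-(benzyloxy)-2-[2,4-bis(benzyloxy)-5-methoxyphenyl]-5,8-dihydroxy-7-methoxy-4H-chromen-4-one | COc1cc(O)c2c(=O)c(OCc3ccccc3)c(-c3cc(OC)c(OCc4ccccc4)cc3OCc3ccccc3)oc2c1O
A6 | alternative 2 | 3-methoxycyclobut-3-ene-1,2-dione | COC1=CC(=O)C1=O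
A7 | alternative 2 | 3-(benzyloxy)-2-[2,4-bis(benzyloxy)-5-methoxyphenyl]-4H-pyran-4-one | COc1cc(-c2occc(=O)c2OCc2ccccc2)c(OCc2ccccc2)cc1OCc1ccccc1
A8 | alternative 3 | methyl (4E)-8-(benzyloxy)-9-[2,4-bis(benzyloxy)-5-methoxyphenyl]-2,5-dimethoxy-3,7,9-trioxonon-4-enoate (racemic at C2 and C8) | COC(=O)C(OC)C(=O)/C=C(/OC)CC(=O)C(OCc1ccccc1)C(=O)c1cc(OC)c(OCc2ccccc2)cc1OCc1ccccc1
A9 | alternative 3 | 2-(benzyloxy)-1-[2,4-bis(benzyloxy)-5-methoxyphenyl]-3-(2,4-dihydroxy-3,6-dimethoxyphenyl)propane-1,3-dione (racemic) | COc1cc(O)c(OC)c(O)c1C(=O)C(OCc1ccccc1)C(=O)c1cc(OC)c(OCc2ccccc2)cc1OCc1ccccc1
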